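The data were computed from invented constants; the scatter is artificial.

Read the two earlier runs first, and let them set limits for ochre and grey before any mechanism is assumed.

| setting | theta | alpha | ochre | grey |
|---|---|---|---|---|
| electrophile | 0.25 M | 0.25 M | 0.25 M | 0.25 M |
| free base | 0.11 M | 0.36 M | 0.200 M | 0.400 M |
| protonated nucleophile | 0.30 M | 0.30 M | 0.300 M | 0.300 M |
| remark | run made earlier | run made earlier |  |  |
| time |  |  | 15 min | 15 min |

| run | time / min | electrophile / % | target / % |
|---|---|---|---|
| theta | 1.33 | 64.5 | 26.4 |
| theta | 2.00 | 59.9 | 27.8 |
| theta | 3.00 | 55.1 | 31.6 |
| theta | 5.00 | 47.5 | 33.1 |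
| theta | 10.0 | 33.6 | 37.8 |
| theta | 15.0 | 25.3 | 37.6 |
| alpha | 1.00 | 29.1 | 69.4 |
| alpha | 3.00 | 23.6 | 74.0 |
| alpha | 5.00 | 20.2 | 75.4 |
| alpha | 8.00 | 16.7 | 75.9 |
| alpha | 12.0 | 16.6 | 79.0 |
| alpha | 15.0 | 12.5 | 79.2 |

(each reading ± 1 percentage point)

1. part of the electrophile that has reacted at the end, ochre
2. part of the electrophile that has reacted at the end, grey
3. what raising the concentration of free base from its lowest to its highest value here does to the part of the electrophile that has reacted (changes below 5 percentage points count as none) (no change / it rises / it falls)

Compare the first readings. Going from theta to alpha adds 1.00 of free base per electrophile charged and 43 percentage points of target, so about 2.33 free base go per target; freeze that at two. Ochre then gets 40.0%, grey 80.0%, theta 22.0% and alpha 72.0%. This fraction, free base charged divided by two and by the electrophile charged, is the base ceiling, with free base as limiting reagent. Use it as the lower bound on what has reacted.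

For the upper bound, divide the electrophile left at 15 min by what the ceiling leaves, and call this the survival share. It reads 0.324 in theta and 0.446 in alpha, so it rose with free base. Ochre lies between the runs, which puts its reacted part between 73.2% and 80.6%. Grey has more free base than alpha, so alpha's share gives its top: between 80.0% and 91.1%. A straight line of the share against free base tightens my own reckoning to 77.9% and 90.7%.

The forecast, reading a “fast burst followed by a slow tail”, gave 79% for ochre and 90.5% for grey, both inside these brackets, and for the trend: it rises.

The flask gives 76.8% for ochre and 89.9% for grey, also inside the brackets; from the lowest free base to the highest, the reacted part: it rises, by 13 points.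

    acid set free + free base ⇌ salt of the base, settled at all times (K = 76100 M⁻¹)
    electrophile + nucleophile → acid set free + target (k = 27.4 M⁻¹ min⁻¹)
    nucleophile ⇌ dormant form (K = 0.438, k = 0.303 min⁻¹)
    free base → decomposition product (k = 5.30 × 10⁻⁵ min⁻¹)
    nucleophile + acid set free ⇌ protonated nucleophile, settled at all times (K = 4700 M⁻¹)
    2 electrophile → self-condensation product (k = 0.223 M⁻¹ min⁻¹)

The main reason for the gap between the two flasks is their difference in free base: grey, at 89.9%, drops to 76.8% when it is given ochre's 0.200 M. The ceiling leaves 60.0% of the charge in ochre and 20.0% in grey, and self-condensation is a part of what takes that rest: without it ochre falls to 56.3% and grey to 85.9%. Now take the neighbour of grey with 0.10 M of free base: its ceiling is 20.0%, and the line's share gives 74.4% reacted. The flask gives 72.9%.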